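If you want the whole substrate of these flasks turned into target, each catalyst you charge has to make 2000 turnovers on average. This turnover demand, substrate charged over catalyst charged, is the turnover number that the next charge has to reach.

all flasks: free catalyst 0.75 mM

| flask | substrate | partner | temperature | remark | time |
|---|---|---|---|---|---|
| summer | 1 M | 3 M | −5 °C | run made earlier |  |
| midnight | 1 M | 3 M | 30 °C | run made earlier |  |
| south-west | 1.5 M | 3.00 M | 60 °C |  | 30 h |
| south | 1.5 M | 3.00 M | 0 °C |  | 30 h |
| south-east | 1.5 M | 3.00 M | 20 °C |  | 30 h |
| north-west | 1.5 M | 3.00 M | 40 °C |  | 30 h |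

- summer (time / h: target / %, substrate / %): 120: 11.5, 90.6; 240: 20.3, 80.2; 360: 29.2, 72.5; 480: 36.6, 62.9; 600: 43.1, 58.0; 720: 50.1, 50.1
- midnight (time / h: target / %, substrate / %): 20.0: 18.9, 80.3; 40.0: 34.8, 63.2; 72.0: 53.2, 47.9; 96.0: 61.6, 35.8; 120: 68.8, 31.2; 144: 74.8, 24.0

(scatter of a reading: 1 percentage point)

- reactions considered so far: partner + free catalyst <-> catalyst intermediate A; catalyst intermediate A <-> catalyst intermediate B; substrate + catalyst intermediate B <-> catalyst intermediate C; catalyst intermediate C -> by-product + catalyst intermediate D; catalyst intermediate D -> free catalyst + target; catalyst intermediate B -> spent catalyst; 2 catalyst intermediate B <-> resting dimer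

1. the flask that comes out highest in amount of target, in percent of the substrate charged, or "all alike" when all lie within 1.5 percentage points (south-west / south / south-east / north-west / all alike)
2. target at the end, in percent of the substrate charged, south-west
3. target at the end, in percent of the substrate charged, south
4. target at the end, in percent of the substrate charged, south-east
5. target at the end, in percent of the substrate charged, north-west

Counted per catalyst, the midnight run turned over at 12.6 h⁻¹ during its first 20.0 h, and the summer run at 1.28 h⁻¹ during its first 120 h, so warming from −5 °C to 30 °C raised the pace to about ten times the colder one. If you take pace in proportion to substrate, my own reckoning puts the midnight pace at 18.9 h⁻¹ for a charge of 1.5 M, which in 30 h converts 28.3 % of the substrate. The south and south-east flasks are both colder than the midnight run, so I expect them below that share and would leave them uncharged.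

Meeting the demand in 30 h takes a steady 66.7 h⁻¹, which is 3.53 times that opening midnight pace, and the warming already seen gave a larger factor. That opening pace does not hold, though: averaged over its whole 144 h the midnight run turned over at 6.93 h⁻¹, slower than at its start, so both the speed and the life of a catalyst stay open. By 144 h the midnight run had made 997 turnovers, about half the demand, but the runs stop at 30 °C. I cannot separate north-west from south-west on these readings, so I would charge both as they stand.

The forecast gives 4.1 % for south, 15.6 % for south-east, 42 % for north-west and 56 % for south-west, and it names south-west, saying of 60 °C that it "likely still wins, but this is uncertain".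

Highest came north-west at 38.9 %, then south-west at 26.9 %, south-east at 16.5 % and south at 4.20 %.

    partner + free catalyst ⇌ catalyst intermediate A (K = 0.210 L mol⁻¹, k = 190 L mol⁻¹ h⁻¹, Ea = 47.0 kJ mol⁻¹, ΔH = 18.0 kJ mol⁻¹)
    catalyst intermediate A ⇌ catalyst intermediate B (K = 1.30, k = 18000 h⁻¹, Ea = 66.0 kJ mol⁻¹, ΔH = −32.0 kJ mol⁻¹)
    substrate + catalyst intermediate B ⇌ catalyst intermediate C (K = 0.510 L mol⁻¹, k = 200 L mol⁻¹ h⁻¹, Ea = 48.0 kJ mol⁻¹, ΔH = −65.0 kJ mol⁻¹)
    catalyst intermediate C → by-product + catalyst intermediate D (k = 4300 h⁻¹, Ea = 64.0 kJ mol⁻¹)
    catalyst intermediate D → free catalyst + target (k = 19000 h⁻¹, Ea = 73.0 kJ mol⁻¹)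
    catalyst intermediate B → spent catalyst (k = 0.0150 h⁻¹, Ea = 104 kJ mol⁻¹)
    2 catalyst intermediate B ⇌ resting dimer, settled at all times (K = 2.90 × 10⁵ L mol⁻¹, ΔH = −6.00 kJ mol⁻¹)
    (constants at 20 °C)

At 30.0 h the south-west flask had made 538 turnovers of the 2000 demanded, with 99.9 % of its catalyst spent, which is 539 turnovers per spent catalyst, while the north-west flask had made 778 with 28.4 % spent, which is 2740 per spent catalyst, a higher count. The south-east flask, read at 300 h, stands at 1640 turnovers with 18.6 % spent, which is 8790 per spent catalyst.

All runs stem from a simulated flask for an exercise; noise was put on by code.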